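## Retrosynthetic overview

- Target numbered as a cyclohex-2-ene-1,2-dicarboxylic acid: C1 (CO2H), C2 (ring alkene, CO2H), C3 (=CH), C4 (=CH–CO2H, exocyclic), C5 (OH, CH2CO2H), C6 (aryl). It comes from a tetraallyl ester, bis(allyl) catechol ether and C5 silyl ether by desilylation and one zerovalent-palladium deallylation.
- That ester comes from a bicyclo[2.2.2]oct-5-en-2-one: allyloxide retro-Claisen opening of the keto bridge gives the C5 CH2CO2R chain and a C2/C4 phosphonate carbanion, which olefinates allyl glyoxylate (C4=CH).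
- The bicycle comes from a Diels–Alder reaction of a 2,4-bis(silyloxy)cyclohexa-1,3-diene with diethyl ethynylphosphonate (bonds C2–C3 and C4–C5). Enabling feature: C5 (bearing OH and CH2CO2H) and C2 (bearing CO2H) stand 1,4 across the ring, so the side-chain carboxyl carbon can be tied to C2 as the keto bridge of a bicyclo[2.2.2]octenone; C5–O and that C=O are then the two oxygens of a cyclohexane-1,3-dione, i.e. of a 1,3-dioxygenated diene with C5 and C2 as termini.
- The dione comes from an enantioselective [4+2] of a 4-aryl-1-ethoxy-1,3-bis(silyloxy)butadiene (from 3,4-dihydroxyphenylacetic acid) with diallyl fumarate, which sets C1 and C6.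
- Ring order: cyclohexane-1,3-dione ring (C1, C2, C5, C6 plus two temporary carbons), then bicyclo[2.2.2]octadiene (target ring C1–C6 closed), then opening of the temporary keto bridge.

Key step: step 6

Assumption: the (S)-oxazaborolidinium catalyst of step 4 is taken to give the (1R,2S) sense at the two fumarate carbons; if the opposite sense is found, its enantiomer is used with no other change.

## Route

Step 1
Reactants: 1 (3,4-dihydroxyphenyl)acetic acid
Product: 3 [3,4-bis(allyloxy)phenyl]acetic acid, via allyl ester 2 (not isolated)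
Conditions: allyl bromide (3.5 equiv), K2CO3, DMF, 60 °C; then 2 M NaOH, MeOH, 23 °C; 1 M HCl work-up
Reagents that add atoms: allyl bromide, C=CCBr; sodium hydroxide, [Na+].[OH-]
Why: Williamson O-allylation of both phenols and the carboxylate, then saponification of the allyl ester alone, should give a catechol protection that withstands bases, silyl triflates and heat and is removed at the end with zerovalent palladium.

Step 2
Reactants: 3 [3,4-bis(allyloxy)phenyl]acetic acid; 4 potassium ethyl malonate
Product: 6 ethyl 4-[3,4-bis(allyloxy)phenyl]-3-oxobutanoate, via acyl imidazolide 5 (not isolated)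
Conditions: 1,1'-carbonyldiimidazole, THF, 23 °C; then 4, MgCl2, Et3N, MeCN, 23 to 40 °C; 1 M HCl work-up
Reagents that add atoms: 1,1'-carbonyldiimidazole, O=C(n1ccnc1)n1ccnc1
Why: C-acylation of the magnesium enolate of the malonate half-ester by the acyl imidazolide followed by decarboxylation (crossed Claisen-type β-keto ester synthesis) should give the β-keto ester.

Step 3
Reactants: 6 ethyl 4-[3,4-bis(allyloxy)phenyl]-3-oxobutanoate
Product: 7 (3Z)-4-[3,4-bis(allyloxy)phenyl]-1-ethoxy-1,3-bis(trimethylsilyloxy)buta-1,3-diene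
Conditions: Me3SiOSO2CF3 (2.3 equiv), Et3N (2.6 equiv), Et2O, 0 to 23 °C
Reagents that add atoms: trimethylsilyl trifluoromethanesulfonate, C[Si](C)(C)OS(=O)(=O)C(F)(F)F
Why: two successive soft enolisations and O-silylations (β-silyloxy enoate, then vinylogous removal of the acidic benzylic hydrogen) should give the 1-alkoxy-1,3-bis(silyloxy)diene, with the aryl group cis to the C3 silyloxy group to avoid allylic strain.

Step 4
Reactants: 7 (3Z)-4-[3,4-bis(allyloxy)phenyl]-1-ethoxy-1,3-bis(trimethylsilyloxy)buta-1,3-diene; 8 diallyl fumarate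
Product: 10 diallyl (1R,2S,3R)-3-[3,4-bis(allyloxy)phenyl]-4,6-dioxocyclohexane-1,2-dicarboxylate, via silyl ketal cycloadduct 9 (not isolated)
Conditions: (S)-1-(2-methylphenyl)-3,3-diphenyltetrahydro-1H,3H-pyrrolo[1,2-c][1,3,2]oxazaborole (20 mol%), HN(SO2CF3)2 (18 mol%), CH2Cl2, −78 to −40 °C; then 1 M HCl, THF, 23 °C
Reagents that add atoms: none
Why: catalytic enantioselective Diels–Alder reaction, in which the chiral oxazaborolidinium ion binds one ester carbonyl of 8, shields one face and holds that ester endo, so the catalyst sets the two fumarate carbons (trans from the E alkene), the endo rule places the aryl carbon trans to its neighbouring ester, and the acid work-up removes both silyl groups and ethanol to unveil the 1,3-dione, whose aryl carbon can still equilibrate to the all-trans arrangement.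

Step 5
Reactants: 10 diallyl (1R,2S,3R)-3-[3,4-bis(allyloxy)phenyl]-4,6-dioxocyclohexane-1,2-dicarboxylate
Product: 11 diallyl (1S,6R)-6-[3,4-bis(allyloxy)phenyl]-3,5-bis(tert-butyldimethylsilyloxy)cyclohexa-2,4-diene-1,2-dicarboxylate
Conditions: t-BuMe2SiOSO2CF3 (2.5 equiv), Et3N (3 equiv), CH2Cl2, 0 to 23 °C
Reagents that add atoms: tert-butyldimethylsilyl trifluoromethanesulfonate, CC(C)(C)[Si](C)(C)OS(=O)(=O)C(F)(F)F
Why: double soft enolisation and O-silylation, in which the second enolisation takes the most acidic remaining hydrogen (on the carbon between ketone and ester), should give the linearly conjugated 1,3-bis(silyloxy)diene with the ester on its terminus while the two sp3 stereocentres stay untouched.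

Step 6
Reactants: 11 diallyl (1S,6R)-6-[3,4-bis(allyloxy)phenyl]-3,5-bis(tert-butyldimethylsilyloxy)cyclohexa-2,4-diene-1,2-dicarboxylate; 12 diethyl ethynylphosphonate
Product: 14 diallyl (1S,4R,7S,8R)-8-[3,4-bis(allyloxy)phenyl]-4-(tert-butyldimethylsilyloxy)-5-(diethoxyphosphoryl)-2-oxobicyclo[2.2.2]oct-5-ene-1,7-dicarboxylate, via bis-silyl cycloadduct 13 (not isolated)
Conditions: PhMe, 90 °C, sealed tube, 2,6-di-tert-butyl-4-methylphenol (cat.); then oxalic acid, THF/H2O, 0 °C
Reagents that add atoms: none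
Why: Thermal normal-electron-demand Diels–Alder reaction: the electron-rich 1,3-bis(silyloxy)diene adds suprafacially across the alkyne, its nucleophilic ester-bearing terminus (target C2) to the unsubstituted β-carbon of the ethynylphosphonate (C3) and its silyloxy terminus (C5) to the phosphorus-bearing carbon (C4), so that C2–C3 and C4–C5 form in one concerted, asynchronous step. The closest known reaction type is the cycloaddition of 2,4-bis(silyloxy)cyclohexa-1,3-dienes with acetylenic esters, sulfones or phosphonates to bicyclo[2.2.2]octa-2,5-dienes. One [4+2] event closes two six-membered rings at once, the target ring C1–C6 and the temporary ring holding the two silyloxy carbons, each by intermolecular two-bond annulation across the diene termini. The new stereocentre C5 (and the temporary bridgehead C2) is set by the C6 stereocentre: allylic 1,2-strain with the C5 silyloxy group holds the aryl group pseudoaxial, and the phosphonate-bearing end of the alkyne should approach the opposite diene face, which places the aryl group syn to the future CH2CO2R carbon and trans to the C5 oxygen. The step needs regioselectivity, secured by the 1,3-dioxygenation pattern that polarises the diene (ortho/para rule), facial selectivity, secured as described, and survival of the adduct against retro-[4+2] loss of the C1–C6 bridge (Alder–Rickert cleavage), secured by the moderate temperature and by hydrolysing the silyl enol ether bridge to the ketone directly afterwards. The bridgehead tertiary silyl ether should survive the mild acid that cleaves the silyl enol ether.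

Step 7
Reactants: 15 diallyl L-tartrate
Product: 16 allyl glyoxylate
Conditions: H5IO6, Et2O, 23 °C; distillation
Reagents that add atoms: none
Why: periodate glycol cleavage (Malaprade reaction) of the tartrate diol should give two molecules of the anhydrous glyoxylate ester.

Step 8
Reactants: 14 diallyl (1S,4R,7S,8R)-8-[3,4-bis(allyloxy)phenyl]-4-(tert-butyldimethylsilyloxy)-5-(diethoxyphosphoryl)-2-oxobicyclo[2.2.2]oct-5-ene-1,7-dicarboxylate; 16 allyl glyoxylate
Product: 18 diallyl (1S,4E,5R,6R)-4-[2-(allyloxy)-2-oxoethylidene]-5-[2-(allyloxy)-2-oxoethyl]-6-[3,4-bis(allyloxy)phenyl]-5-(tert-butyldimethylsilyloxy)cyclohex-2-ene-1,2-dicarboxylate, via phosphonate carbanion 17 (not isolated)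
Conditions: NaH, allyl alcohol (1.05 equiv each), THF, 0 °C; 14, −40 to 0 °C; then 16, −78 to 0 °C; AcOH quench
Reagents that add atoms: prop-2-en-1-ol (used as its sodium alkoxide), C=CCO
Why: Proposed new method: allyloxide adds to the strained bridging ketone and the tetrahedral intermediate breaks the bond to the bridgehead carbon (retro-Claisen of a non-enolisable β-keto ester), which turns the keto bridge into the C5 CH2CO2allyl chain and leaves a carbanion delocalised over C2 (α to the ester) and C4 (α to phosphorus); this vinylogous phosphonate anion should olefinate allyl glyoxylate at C4 (Horner–Wadsworth–Emmons) to give the exocyclic acrylate with its ester turned away from the quaternary C5 (E) while C2=C3 stays conjugated with the C2 ester; the closest known reaction types are the alkoxide retro-Dieckmann opening of bridged bicyclic β-keto esters and the Horner–Wadsworth–Emmons reaction of 4-phosphonocrotonate anions with aldehydes, here joined through a carbanion made by C–C cleavage instead of deprotonation.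

Step 9
Reactants: 18 diallyl (1S,4E,5R,6R)-4-[2-(allyloxy)-2-oxoethylidene]-5-[2-(allyloxy)-2-oxoethyl]-6-[3,4-bis(allyloxy)phenyl]-5-(tert-butyldimethylsilyloxy)cyclohex-2-ene-1,2-dicarboxylate
Product: 19 diallyl (1S,4E,5R,6R)-4-[2-(allyloxy)-2-oxoethylidene]-5-[2-(allyloxy)-2-oxoethyl]-6-[3,4-bis(allyloxy)phenyl]-5-hydroxycyclohex-2-ene-1,2-dicarboxylate
Conditions: HF·pyridine, pyridine/THF, 0 to 23 °C
Reagents that add atoms: none
Why: fluoride-induced cleavage of the tertiary silyl ether under buffered, non-basic conditions should leave the allyl esters, the dienoate and the C1 stereocentre untouched, and the E acrylate cannot lactonise onto the freed hydroxyl.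

Step 10
Reactants: 19 diallyl (1S,4E,5R,6R)-4-[2-(allyloxy)-2-oxoethylidene]-5-[2-(allyloxy)-2-oxoethyl]-6-[3,4-bis(allyloxy)phenyl]-5-hydroxycyclohex-2-ene-1,2-dicarboxylate
Product: 20 (1S,4E,5R,6R)-5-(carboxymethyl)-4-(carboxymethylidene)-6-(3,4-dihydroxyphenyl)-5-hydroxycyclohex-2-ene-1,2-dicarboxylic acid (CNP0109568.2)
Conditions: Pd(PPh3)4 (10 mol%), morpholine (12 equiv), THF, 23 °C, argon; then aqueous HCl to pH 2, reverse-phase chromatography
Reagents that add atoms: none
Why: Tsuji–Trost-type deallylation, in which zerovalent palladium ionises the four allyl esters and both allyl aryl ethers to π-allyl complexes that morpholine captures, should release the tetra-acid catechol under near-neutral conditions that avoid double-bond migration and aromatisation.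

## Compound list

1 | (3,4-dihydroxyphenyl)acetic acid | OC(=O)Cc1ccc(O)c(O)c1 | starting material
2 | allyl [3,4-bis(allyloxy)phenyl]acetate | C=CCOC(=O)Cc1ccc(OCC=C)c(OCC=C)c1 | intermediate
3 | [3,4-bis(allyloxy)phenyl]acetic acid | OC(=O)Cc1ccc(OCC=C)c(OCC=C)c1 | intermediate
4 | potassium ethyl malonate | CCOC(=O)CC(=O)[O-].[K+] | starting material
5 | 1-{[3,4-bis(allyloxy)phenyl]acetyl}imidazole | O=C(Cc1ccc(OCC=C)c(OCC=C)c1)n1ccnc1 | intermediate
6 | ethyl 4-[3,4-bis(allyloxy)phenyl]-3-oxobutanoate | CCOC(=O)CC(=O)Cc1ccc(OCC=C)c(OCC=C)c1 | intermediate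
7 | (3Z)-4-[3,4-bis(allyloxy)phenyl]-1-ethoxy-1,3-bis(trimethylsilyloxy)buta-1,3-diene (ketene acetal geometry immaterial) | C[Si](C)(C)O/C(C=C(OCC)O[Si](C)(C)C)=C\c1ccc(OCC=C)c(OCC=C)c1 | intermediate
8 | diallyl fumarate | C=CCOC(=O)/C=C/C(=O)OCC=C | starting material
9 | diallyl (1R,2S,3R)-3-[3,4-bis(allyloxy)phenyl]-6-ethoxy-4,6-bis(trimethylsilyloxy)cyclohex-4-ene-1,2-dicarboxylate (either configuration at C6) | CCOC1(O[Si](C)(C)C)C=C(O[Si](C)(C)C)[C@@H](c2ccc(OCC=C)c(OCC=C)c2)[C@H](C(=O)OCC=C)[C@H]1C(=O)OCC=C | intermediate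
10 | diallyl (1R,2S,3R)-3-[3,4-bis(allyloxy)phenyl]-4,6-dioxocyclohexane-1,2-dicarboxylate (drawn as the diketone) | O=C1[C@H](C(=O)OCC=C)[C@@H](C(=O)OCC=C)[C@H](c2ccc(OCC=C)c(OCC=C)c2)C(=O)C1 | intermediate
11 | diallyl (1S,6R)-6-[3,4-bis(allyloxy)phenyl]-3,5-bis(tert-butyldimethylsilyloxy)cyclohexa-2,4-diene-1,2-dicarboxylate | C=CCOC(=O)C1=C(O[Si](C)(C)C(C)(C)C)C=C(O[Si](C)(C)C(C)(C)C)[C@@H](c2ccc(OCC=C)c(OCC=C)c2)[C@@H]1C(=O)OCC=C | intermediate
12 | diethyl ethynylphosphonate | CCOP(=O)(OCC)C#C | starting material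
13 | diallyl (1S,4S,7S,8R)-8-[3,4-bis(allyloxy)phenyl]-2,4-bis(tert-butyldimethylsilyloxy)-5-(diethoxyphosphoryl)bicyclo[2.2.2]octa-2,5-diene-1,7-dicarboxylate | C=CCOC(=O)[C@@]12C=C(P(=O)(OCC)OCC)[C@@](O[Si](C)(C)C(C)(C)C)(C=C1O[Si](C)(C)C(C)(C)C)[C@@H](c3ccc(OCC=C)c(OCC=C)c3)[C@@H]2C(=O)OCC=C | intermediate
14 | diallyl (1S,4R,7S,8R)-8-[3,4-bis(allyloxy)phenyl]-4-(tert-butyldimethylsilyloxy)-5-(diethoxyphosphoryl)-2-oxobicyclo[2.2.2]oct-5-ene-1,7-dicarboxylate | C=CCOC(=O)[C@@]12C=C(P(=O)(OCC)OCC)[C@@](O[Si](C)(C)C(C)(C)C)(CC1=O)[C@@H](c3ccc(OCC=C)c(OCC=C)c3)[C@@H]2C(=O)OCC=C | intermediate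
15 | diallyl L-tartrate, (2R,3R) | C=CCOC(=O)[C@H](O)[C@@H](O)C(=O)OCC=C | starting material
16 | allyl glyoxylate | C=CCOC(=O)C=O | intermediate
17 | sodium salt of the ring-opened carbanion: diallyl (1S,5R,6R)-5-[2-(allyloxy)-2-oxoethyl]-6-[3,4-bis(allyloxy)phenyl]-5-(tert-butyldimethylsilyloxy)-4-(diethoxyphosphoryl)cyclohex-2-ene-1,2-dicarboxylate deprotonated at C4 (one resonance form) | [Na+].CCOP(=O)(OCC)[C-]1C=C(C(=O)OCC=C)[C@@H](C(=O)OCC=C)[C@H](c2ccc(OCC=C)c(OCC=C)c2)[C@]1(O[Si](C)(C)C(C)(C)C)CC(=O)OCC=C | intermediate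
18 | diallyl (1S,4E,5R,6R)-4-[2-(allyloxy)-2-oxoethylidene]-5-[2-(allyloxy)-2-oxoethyl]-6-[3,4-bis(allyloxy)phenyl]-5-(tert-butyldimethylsilyloxy)cyclohex-2-ene-1,2-dicarboxylate | C=CCOC(=O)/C=C1\C=C(C(=O)OCC=C)[C@@H](C(=O)OCC=C)[C@H](c2ccc(OCC=C)c(OCC=C)c2)[C@]1(O[Si](C)(C)C(C)(C)C)CC(=O)OCC=C | intermediate
19 | diallyl (1S,4E,5R,6R)-4-[2-(allyloxy)-2-oxoethylidene]-5-[2-(allyloxy)-2-oxoethyl]-6-[3,4-bis(allyloxy)phenyl]-5-hydroxycyclohex-2-ene-1,2-dicarboxylate | C=CCOC(=O)/C=C1\C=C(C(=O)OCC=C)[C@@H](C(=O)OCC=C)[C@H](c2ccc(OCC=C)c(OCC=C)c2)[C@]1(O)CC(=O)OCC=C | intermediate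
20 | (1S,4E,5R,6R)-5-(carboxymethyl)-4-(carboxymethylidene)-6-(3,4-dihydroxyphenyl)-5-hydroxycyclohex-2-ene-1,2-dicarboxylic acid | O=C(O)/C=C1\C=C(C(=O)O)[C@@H](C(=O)O)[C@H](c2ccc(O)c(O)c2)[C@]1(O)CC(=O)O | target

## Step count and risks

Total step count: 10. Longest linear sequence: 9 steps (steps 1 to 6 and 8 to 10); step 7 prepares a reagent.

Steps most likely to fail:

1. Step 8 (proposed new method). The carbanion at C4 sits next to the quaternary C5 and may add too slowly to the glyoxylate; meanwhile alkoxide-mediated proton transfer on the product dienoate could move the double bonds into the ring and lead on to aromatisation with loss of the C5 oxygen; the olefination may also give part of the Z acrylate. Fallback, from 14 back to 18 by known reactions run separately: sodium allyloxide (1.0 equiv, THF, −40 °C) is quenched with acetic acid as soon as the retro-Claisen opening is complete, which gives the isolable allylic phosphonate F1; this is then olefinated with 16 under the LiCl/DBU variant of the Horner–Wadsworth–Emmons reaction in MeCN, without any alkoxide, to reach 18.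

2. Step 6. Cycloaddition at two fully substituted diene termini may be slow, so that retro-[4+2] loss of the cinnamate bridge and aromatisation, or erosion of facial selectivity at higher temperature, compete. Fallback, from 11 back to 18 with a far more reactive acetylene equivalent and a sulfone-based olefination: 11 and ethynyl 4-methylphenyl sulfone (PhMe, 40–50 °C) give the bis-silyl sulfonyl cycloadduct F2, hydrolysed with oxalic acid to the sulfonyl ketone F3; sodium allyloxide opens F3 to the ring-opened sulfonyl carbanion F4, which is added to 16 and acetylated (Ac2O) to the β-acetoxy sulfone F5; reductive elimination with SmI2 in THF (Julia–Lythgoe olefination) gives 18.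

3. Step 4. Enantioface discrimination on the fumarate may be insufficient, or the reaction may stop at the open-chain Michael adduct, which would later close to the isomeric 2-acyl dione. Fallback, from 7 and 8 back to 10: the uncatalysed thermal cycloaddition (PhMe, 80 °C) gives 9 together with its enantiomer, the silyl ketal cycloadduct F6; acid hydrolysis gives 10 and its enantiomer, the dione F7; 10 is separated by preparative chromatography on a chiral stationary phase (or by crystallisation of a salt of this vinylogous acid with a chiral amine) and carried into step 5.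

## Further compounds

F1 | step 8 | diallyl (1S,5R,6R)-5-[2-(allyloxy)-2-oxoethyl]-6-[3,4-bis(allyloxy)phenyl]-5-(tert-butyldimethylsilyloxy)-4-(diethoxyphosphoryl)cyclohex-2-ene-1,2-dicarboxylate (either configuration at C4) | CCOP(=O)(OCC)C1C=C(C(=O)OCC=C)[C@@H](C(=O)OCC=C)[C@H](c2ccc(OCC=C)c(OCC=C)c2)[C@]1(O[Si](C)(C)C(C)(C)C)CC(=O)OCC=C
F2 | step 6 | diallyl 8-[3,4-bis(allyloxy)phenyl]-2,4-bis(tert-butyldimethylsilyloxy)-5-(4-methylphenylsulfonyl)bicyclo[2.2.2]octa-2,5-diene-1,7-dicarboxylate (same relative and absolute arrangement as 13) | C=CCOC(=O)[C@@]12C=C(S(=O)(=O)c3ccc(C)cc3)[C@@](O[Si](C)(C)C(C)(C)C)(C=C1O[Si](C)(C)C(C)(C)C)[C@@H](c4ccc(OCC=C)c(OCC=C)c4)[C@@H]2C(=O)OCC=C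
F3 | step 6 | diallyl 8-[3,4-bis(allyloxy)phenyl]-4-(tert-butyldimethylsilyloxy)-5-(4-methylphenylsulfonyl)-2-oxobicyclo[2.2.2]oct-5-ene-1,7-dicarboxylate (same arrangement as 14) | C=CCOC(=O)[C@@]12C=C(S(=O)(=O)c3ccc(C)cc3)[C@@](O[Si](C)(C)C(C)(C)C)(CC1=O)[C@@H](c4ccc(OCC=C)c(OCC=C)c4)[C@@H]2C(=O)OCC=C
F4 | step 6 | sodium salt of the ring-opened sulfonyl carbanion (sulfone analogue of 17, one resonance form) | [Na+].Cc1ccc(cc1)S(=O)(=O)[C-]1C=C(C(=O)OCC=C)[C@@H](C(=O)OCC=C)[C@H](c2ccc(OCC=C)c(OCC=C)c2)[C@]1(O[Si](C)(C)C(C)(C)C)CC(=O)OCC=C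
F5 | step 6 | diallyl (1S,5R,6R)-4-[1-acetoxy-2-(allyloxy)-2-oxoethyl]-5-[2-(allyloxy)-2-oxoethyl]-6-[3,4-bis(allyloxy)phenyl]-5-(tert-butyldimethylsilyloxy)-4-(4-methylphenylsulfonyl)cyclohex-2-ene-1,2-dicarboxylate (mixture at the two new centres) | C=CCOC(=O)C(OC(C)=O)C1(S(=O)(=O)c2ccc(C)cc2)C=C(C(=O)OCC=C)[C@@H](C(=O)OCC=C)[C@H](c3ccc(OCC=C)c(OCC=C)c3)[C@]1(O[Si](C)(C)C(C)(C)C)CC(=O)OCC=C
F6 | step 4 | diallyl (1S,2R,3S)-3-[3,4-bis(allyloxy)phenyl]-6-ethoxy-4,6-bis(trimethylsilyloxy)cyclohex-4-ene-1,2-dicarboxylate (enantiomer of 9) | CCOC1(O[Si](C)(C)C)C=C(O[Si](C)(C)C)[C@H](c2ccc(OCC=C)c(OCC=C)c2)[C@@H](C(=O)OCC=C)[C@@H]1C(=O)OCC=C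
F7 | step 4 | diallyl (1S,2R,3S)-3-[3,4-bis(allyloxy)phenyl]-4,6-dioxocyclohexane-1,2-dicarboxylate (enantiomer of 10) | O=C1[C@@H](C(=O)OCC=C)[C@H](C(=O)OCC=C)[C@@H](c2ccc(OCC=C)c(OCC=C)c2)C(=O)C1
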